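Don't take the flat tops of the early runs for end points.

| setting | oak | elm | birch | teal | grey | amber | red | green |
|---|---|---|---|---|---|---|---|---|
| starting material | 0.91 M | 0.91 M | 0.91 M | 0.91 M | 0.91 M | 0.91 M | 0.91 M | 0.91 M |
| reagent | 0.23 M | 0.89 M | 3 M | 0.637 M | 0.400 M | 0.300 M | 1.00 M | 2.50 M |
| protic impurity | 0.91 M | 0.91 M | 0.91 M | 0.910 M | 0.910 M | 0.910 M | 0.910 M | 0.910 M |
| catalyst | 46 mM | 46 mM | 46 mM | 46 mM | 46 mM | 46 mM | 46 mM | 46 mM |
| remark | run made earlier | run made earlier | run made earlier |  |  |  |  |  |
| time |  |  |  | 30 h | 30 h | 30 h | 30 h | 30 h |

| run | time / h | target / % |
|---|---|---|
| oak | 2.00 | 4.9 |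
| oak | 5.00 | 9.5 |
| oak | 10.0 | 9.7 |
| oak | 15.0 | 10.9 |
| elm | 2.00 | 18.4 |
| elm | 5.00 | 28.2 |
| elm | 10.0 | 31.2 |
| elm | 15.0 | 30.7 |
| birch | 4.00 | 52.5 |
| birch | 8.00 | 51.7 |
| birch | 12.0 | 47.4 |
| birch | 15.0 | 43.8 |

(standard deviation of a reading: 0.5 percentage points)

- amounts and yields of target count crystals too
- given per volume of solution although it is solid: crystals
- the numbers in the tables scatter by 0.5 percentage points (one standard deviation)
- on the list of suspects stand: crystals <-> target; target + catalyst <-> isomer of the product + catalyst; starting material + reagent <-> target; starting material + protic impurity -> quenched substrate; starting material + reagent <-> isomer of the product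

- all flasks from highest to lowest amount of target, in percent of the starting material charged, at 30 h (teal / grey / amber / red / green)
- the same order at 5.0 d (teal / grey / amber / red / green)
- the amount of target, in percent of the starting material charged of the flask you put first, at 30 h
- the amount of target, in percent of the starting material charged of the flask you put last, at 30 h

Run the flask in slow motion, counting everything as a fraction of the starting material charged. On the list of suspects, starting material and reagent join reversibly to target or to its isomer, the catalyst may turn target into isomer, protic impurity may quench starting material, and target may crystallise.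

At the first reading target goes with the reagent: at 2.00 h elm reads 3.76 times oak, on 3.87 times the reagent. Now write the reagent balance. In oak the reagent is the limiting reagent, its charge worth 25.3% of the starting material, and each product takes one reagent, so target at 10.9% stands under that line.

In the middle the rise in elm stops: elm moves 0.5 percentage points between its last readings, against a scatter of 0.5 points. Then comes the stage that matters, for 30 h lies beyond the last reading of any run. Birch falls from 52.5% at 4.00 h to 43.8% at 15.0 h. Treat that fall as a decay and read from it 60.7 h, the time over which target shrinks by a factor e, the fade time.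

My reckoning ranks the flasks by reagent charged at both times and fades each from the last reading of its nearest run. Green, from birch, gives 34.2%. Amber, from oak scaled up to its own reagent line of 33.0%, gives 11.1%.

The forecast gives green > red > teal > grey > amber at 30 h and green > red > teal > grey > amber at 5.0 d, with 31% for the first flask and 11.5% for the last. Its ground for the ranking: “That loss should affect all flasks by a similar fraction, so I expect no crossing.” My order is the same, but my top stands higher than its figure and my low lower.

The flasks run green > red > teal > grey > amber at 30 h and green > red > teal > grey > amber at 5.0 d, with 37.7% in green and 11.2% in amber, so the forecast's top is 6.7 points low.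

    crystals ⇌ target, rate k1*(cs1 - [target]) while solid is left; crystals form when [target] > cs1 (solubility = 0.590 M, k = 0.260 h⁻¹)
    target + catalyst ⇌ isomer of the product + catalyst, rate k2*[catalyst]*[target] forward; the back reaction follows from the equilibrium constant (k = 0.860 M⁻¹ h⁻¹)
    starting material + reagent ⇌ target (K = 3.10 M⁻¹, k = 0.160 M⁻¹ h⁻¹)
    starting material + protic impurity → quenched substrate (k = 0.0150 M⁻¹ h⁻¹)
    starting material + reagent ⇌ isomer of the product (K = 4.50 M⁻¹, k = 0.0670 M⁻¹ h⁻¹)

Green at 30.0 h holds 50.2% as isomer beside that target. Fade green's value by the fade time and it gives 8.56% at 5.0 d, but green reads 33.1%, which over that stretch averages a fade time of 694 h, far longer than the one read from birch.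

Now stop green at 12 h, inside the span of birch's readings. Birch's first reading faded by 60.7 h gives 46.0%, and green at that time holds 46.4% as target.

Readings and results were computed with constants of no real substance, and the scatter is random.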